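Ring A is labelled a1 (OMe), a2 (H), a3 (OH), a4 (4-hydroxybenzyl), a5 (ethylene bridge) and a6 (4-hydroxybenzyl). The plan removes the two different carbon groups on the adjacent atoms a5 and a6 together, which leads back to an a5-a6 aryne. Since a6 adjoins the methoxy-bearing a1, that aryne is polarised. The ring B copper acetylide should bond to a5, and the arylcopper left at a6 is then benzylated. One operation thus forms two C-C bonds and unites three fragments. The precursor is the a6-trimethylsilyl a5-triflate, already carrying the a4 benzyl group and benzyl ethers. A single hydrogenation completes the target.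

Key step: step 14

Assumption: 4-(benzyloxy)phenylmagnesium bromide is taken as the commercial THF solution (it can equally be made from 1-(benzyloxy)-4-bromobenzene and magnesium). The target has no stereocentre, and the two carbinols on the way are racemic, each losing its only stereocentre one step later.

Step 1
Reactants: 1 2,4,6-trimethoxybenzaldehyde
Product: 2 2,6-dihydroxy-4-methoxybenzaldehyde
Conditions: AlCl3 (4 equiv), CH2Cl2, 0 °C to reflux; then cold 1 M HCl
Reagents that add atoms: none
Why: Chelation-assisted Lewis acid ether cleavage, in which AlCl3 held on the formyl oxygen reaches only the two ortho methoxy groups (as in the standard conversion of 2,6-dimethoxybenzaldehyde into 2,6-dihydroxybenzaldehyde), so the para methoxy group (future a1) stays and the carbon substituent sits unambiguously between the two hydroxyls, a placement that electrophilic formylation of 5-methoxyresorcinol would not deliver cleanly.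

Step 2
Reactants: 2 2,6-dihydroxy-4-methoxybenzaldehyde
Product: 3 2-(benzyloxy)-6-hydroxy-4-methoxybenzaldehyde
Conditions: BnBr (1.0 equiv), K2CO3 (1.1 equiv), acetone, rt to 40 °C
Reagents that add atoms: benzyl bromide, BrCc1ccccc1
Why: Williamson ether synthesis under hydrogen-bond control, since after the first benzylation the remaining hydroxyl is locked to the aldehyde oxygen and is a much poorer nucleophile, so one equivalent of halide should stop largely at the monoether.

Step 3
Reactants: 3 2-(benzyloxy)-6-hydroxy-4-methoxybenzaldehyde; 4 4-(benzyloxy)phenylmagnesium bromide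
Product: 5 racemic 3-(benzyloxy)-2-{[4-(benzyloxy)phenyl](hydroxy)methyl}-5-methoxyphenol
Conditions: 4 (2.3 equiv), THF, 0 °C to rt; then H2O
Reagents that add atoms: none
Why: Grignard 1,2-addition to a salicylaldehyde, in which the first equivalent deprotonates the phenol and the magnesium phenoxide chelate activates the aldehyde for the second, the new carbinol centre being formed racemic and erased in step 4.

Step 4
Reactants: 5 racemic 3-(benzyloxy)-2-{[4-(benzyloxy)phenyl](hydroxy)methyl}-5-methoxyphenol
Product: 6 3-(benzyloxy)-2-[4-(benzyloxy)benzyl]-5-methoxyphenol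
Conditions: crude 5, Et3SiH (5 equiv), TFA (2 equiv), CH2Cl2 (dilute), -20 to 0 °C
Reagents that add atoms: none
Why: Ionic hydrogenation (Kursanov-Parnes type), in which mild acid ionises the carbinol to a benzhydryl cation stabilised by both rings and the large excess of silane delivers hydride before another arene can attack, while aryl benzyl ethers tolerate dilute TFA at this temperature.

Step 5
Reactants: 6 3-(benzyloxy)-2-[4-(benzyloxy)benzyl]-5-methoxyphenol
Product: 7 3-(benzyloxy)-2-[4-(benzyloxy)benzyl]-5-methoxyphenyl N-isopropylcarbamate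
Conditions: i-PrNCO (1.5 equiv), Et3N (0.2 equiv), CH2Cl2, rt
Reagents that add atoms: isopropyl isocyanate, CC(C)N=C=O
Why: Base-catalysed addition of a phenol to an isocyanate gives the N-monoalkyl carbamate, chosen over an N,N-dialkyl carbamate because it can later be removed by a mild E1cB cleavage that an electron-rich arylsilane survives.

Step 6
Reactants: 7 3-(benzyloxy)-2-[4-(benzyloxy)benzyl]-5-methoxyphenyl N-isopropylcarbamate
Product: 11 3-(benzyloxy)-2-[4-(benzyloxy)benzyl]-5-methoxy-6-(trimethylsilyl)phenyl N-isopropylcarbamate, via N-silyl carbamate 8 (not isolated), via a6-aryllithium 9 (not isolated), via N-silyl a6-silyl carbamate 10 (not isolated)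
Conditions: TBSOTf, TMEDA, Et2O, 0 °C to rt; n-BuLi, TMEDA, -78 °C; Me3SiCl, -78 °C to rt; then 1 M aq. NaHSO4, 0 °C, brief
Reagents that add atoms: chlorotrimethylsilane, C[Si](C)(C)Cl
Why: Directed ortho-metalation of an in situ N-silylated O-aryl N-isopropylcarbamate, where the carbamate is the strongest director on the ring, its other ortho site a4 is blocked and a6 lies between it and the methoxy group, so n-BuLi held in a six-membered pre-lithiation complex should remove the a6 proton at -78 °C faster than the a4 CH2 protons (reached only through a seven-membered array) or the benzyl ether CH2 protons, and Me3SiCl then traps the aryllithium.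

Step 7
Reactants: 11 3-(benzyloxy)-2-[4-(benzyloxy)benzyl]-5-methoxy-6-(trimethylsilyl)phenyl N-isopropylcarbamate
Product: 13 3-(benzyloxy)-2-[4-(benzyloxy)benzyl]-5-methoxy-6-(trimethylsilyl)phenyl trifluoromethanesulfonate, via silylphenol 12 (not isolated)
Conditions: Et2NH, DBU, MeCN, 40 °C; then PhNTf2, rt
Reagents that add atoms: N-phenylbis(trifluoromethanesulfonimide), O=S(=O)(N(c1ccccc1)S(=O)(=O)C(F)(F)F)C(F)(F)F
Why: E1cB carbamate cleavage followed by phenol triflation in one flask, in which DBU removes the N-H proton, isopropyl isocyanate departs and is scavenged by Et2NH, and the freed phenoxide is sulfonylated without any acid that could cleave the aryl-silicon bond.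

Step 8
Reactants: 14 4-bromo-2-hydroxybenzaldehyde
Product: 15 2-(benzyloxy)-4-bromobenzaldehyde
Conditions: BnBr (1.2 equiv), K2CO3, DMF, rt
Reagents that add atoms: benzyl bromide, BrCc1ccccc1
Why: Williamson ether synthesis on the only acidic hydroxyl, with excess halide in DMF overcoming the hydrogen bond to the aldehyde.

Step 9
Reactants: 15 2-(benzyloxy)-4-bromobenzaldehyde; 4 4-(benzyloxy)phenylmagnesium bromide
Product: 16 racemic [2-(benzyloxy)-4-bromophenyl][4-(benzyloxy)phenyl]methanol
Conditions: 4 (1.2 equiv), THF, -20 to 0 °C; then H2O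
Reagents that add atoms: none
Why: Grignard 1,2-addition, which is far faster than any bromine-magnesium exchange of an arylmagnesium bromide with the ring bromide, the carbinol centre being racemic and removed in step 10.

Step 10
Reactants: 16 racemic [2-(benzyloxy)-4-bromophenyl][4-(benzyloxy)phenyl]methanol
Product: 17 2-(benzyloxy)-1-[4-(benzyloxy)benzyl]-4-bromobenzene
Conditions: Et3SiH (3 equiv), TFA (5 equiv), CH2Cl2, 0 °C to rt
Reagents that add atoms: none
Why: Ionic hydrogenation through the alkoxy-stabilised benzhydryl cation removes the hydroxyl while sparing the aryl bromide and both benzyl ethers, which catalytic hydrogenolysis would not.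

Step 11
Reactants: 17 2-(benzyloxy)-1-[4-(benzyloxy)benzyl]-4-bromobenzene
Product: 18 ({3-(benzyloxy)-4-[4-(benzyloxy)benzyl]phenyl}ethynyl)trimethylsilane
Conditions: HC≡CSiMe3 (1.5 equiv), PdCl2(PPh3)2 (3 mol %), CuI (5 mol %), Et3N, 70 °C, sealed vessel
Reagents that add atoms: ethynyltrimethylsilane, C#C[Si](C)(C)C
Why: Sonogashira coupling of an unhindered aryl bromide that has both ortho positions free, the silyl cap preventing double coupling and alkyne homocoupling.

Step 12
Reactants: 18 ({3-(benzyloxy)-4-[4-(benzyloxy)benzyl]phenyl}ethynyl)trimethylsilane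
Product: 19 2-(benzyloxy)-1-[4-(benzyloxy)benzyl]-4-ethynylbenzene
Conditions: K2CO3 (0.2 equiv), MeOH/THF, rt
Reagents that add atoms: none
Why: Base-catalysed methanolysis of an alkynylsilane (protodesilylation) frees the terminal alkyne under conditions to which ethers and the diarylmethane are inert.

Step 13
Reactants: 20 4-(benzyloxy)benzyl alcohol
Product: 21 4-(benzyloxy)benzyl bromide
Conditions: PBr3 (0.4 equiv), Et2O, 0 °C; used at once
Reagents that add atoms: phosphorus tribromide, BrP(Br)Br
Why: Conversion of a benzylic alcohol into the bromide through its phosphite ester and bromide displacement, run cold and used fresh because a p-alkoxybenzylic bromide is labile on storage.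

Step 14
Reactants: 13 3-(benzyloxy)-2-[4-(benzyloxy)benzyl]-5-methoxy-6-(trimethylsilyl)phenyl trifluoromethanesulfonate; 19 2-(benzyloxy)-1-[4-(benzyloxy)benzyl]-4-ethynylbenzene; 21 4-(benzyloxy)benzyl bromide
Product: 25 1-(benzyloxy)-2,4-bis[4-(benzyloxy)benzyl]-3-({3-(benzyloxy)-4-[4-(benzyloxy)benzyl]phenyl}ethynyl)-5-methoxybenzene, via a5-a6 aryne 22 (not isolated), via copper acetylide 23 (not isolated), via a6-arylcopper 24 (not isolated)
Conditions: CuI (20 mol %), K2CO3 (2 equiv), CsF (3 equiv), MeCN/THF 1:1, 50 °C; 13 (1.3 equiv) fed slowly into 19 (1 equiv) and 21 (2.5 equiv)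
Reagents that add atoms: none
Why: Proposed new method: fluoride attacks the silicon of 13 and triflate departs to give aryne 22, the copper acetylide 23 (from 19, CuI and K2CO3) adds across the strained triple bond, and the arylcopper 24 so formed is alkylated by the benzylic bromide 21, by SN2-type oxidative addition to a trivalent copper species and reductive elimination, which returns monovalent copper to the cycle. The closest known reaction type is the CuI-catalysed three-component coupling of arynes, terminal alkynes and allylic halides; a benzylic halide as third partner is the untested part, and it is reasoned to work because a p-alkoxybenzylic bromide matches an allylic halide in SN2 reactivity and arylcopper reagents are known to couple with benzylic halides. Regioselectivity is required and comes from ring A itself: the oxygen on a1 is a sigma acceptor, so in 22 the internal angle opens at a5 and closes at a6, which makes a5 the site of nucleophilic attack and places the metal on a6, where the adjacent C-O dipole stabilises the developing carbanion character, as is established for 3-alkoxybenzynes. This electronic bias must outweigh the steric repulsion from the a4 benzyl group next to a5, a demand eased by the cylindrical, unbranched shape of an acetylide. Chemoselectivity is also required: the sp-bound copper of 23 is a sluggish partner for 21 whereas the sp2-bound copper of 24 is a good one, and the slow feed of 13, the excess of 21 and the carbonate (which keeps free C-H acid low) should hold back direct alkyne benzylation and protonation of 24. No ring is closed and no stereocentre is created.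

Step 15
Reactants: 25 1-(benzyloxy)-2,4-bis[4-(benzyloxy)benzyl]-3-({3-(benzyloxy)-4-[4-(benzyloxy)benzyl]phenyl}ethynyl)-5-methoxybenzene
Product: 26 2,4-bis(4-hydroxybenzyl)-3-{2-[3-hydroxy-4-(4-hydroxybenzyl)phenyl]ethyl}-5-methoxyphenol (CNP0207338.0)
Conditions: H2 (3 bar), 10% Pd/C, THF/MeOH 1:1, rt
Reagents that add atoms: none
Why: Heterogeneous catalytic hydrogenation saturates the alkyne through the stilbene to the ethylene bridge and hydrogenolyses the five aryl benzyl ethers, while the diarylmethane C-C bonds, the methyl ether and the arenes are inert to Pd/C under mild pressure, and no hydroxyl stands ortho to the alkyne so no benzofuran can form.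

Compound list
1 | 2,4,6-trimethoxybenzaldehyde | COc1cc(OC)c(C=O)c(OC)c1 | starting material
2 | 2,6-dihydroxy-4-methoxybenzaldehyde | COc1cc(O)c(C=O)c(O)c1 | intermediate
3 | 2-(benzyloxy)-6-hydroxy-4-methoxybenzaldehyde | COc1cc(OCc2ccccc2)c(C=O)c(O)c1 | intermediate
4 | 4-(benzyloxy)phenylmagnesium bromide | Br[Mg]c1ccc(OCc2ccccc2)cc1 | starting material
5 | racemic 3-(benzyloxy)-2-{[4-(benzyloxy)phenyl](hydroxy)methyl}-5-methoxyphenol | COc1cc(OCc2ccccc2)c(C(O)c2ccc(OCc3ccccc3)cc2)c(O)c1 | intermediate
6 | 3-(benzyloxy)-2-[4-(benzyloxy)benzyl]-5-methoxyphenol | COc1cc(OCc2ccccc2)c(Cc2ccc(OCc3ccccc3)cc2)c(O)c1 | intermediate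
7 | 3-(benzyloxy)-2-[4-(benzyloxy)benzyl]-5-methoxyphenyl N-isopropylcarbamate | COc1cc(OCc2ccccc2)c(Cc2ccc(OCc3ccccc3)cc2)c(OC(=O)NC(C)C)c1 | intermediate
8 | N-(tert-butyldimethylsilyl) derivative of carbamate 7 | COc1cc(OCc2ccccc2)c(Cc2ccc(OCc3ccccc3)cc2)c(OC(=O)N(C(C)C)[Si](C)(C)C(C)(C)C)c1 | intermediate
9 | a6-lithiated N-silyl carbamate | COc1cc(OCc2ccccc2)c(Cc2ccc(OCc3ccccc3)cc2)c(OC(=O)N(C(C)C)[Si](C)(C)C(C)(C)C)c1[Li] | intermediate
10 | a6-trimethylsilyl N-(tert-butyldimethylsilyl) carbamate | COc1cc(OCc2ccccc2)c(Cc2ccc(OCc3ccccc3)cc2)c(OC(=O)N(C(C)C)[Si](C)(C)C(C)(C)C)c1[Si](C)(C)C | intermediate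
11 | 3-(benzyloxy)-2-[4-(benzyloxy)benzyl]-5-methoxy-6-(trimethylsilyl)phenyl N-isopropylcarbamate | COc1cc(OCc2ccccc2)c(Cc2ccc(OCc3ccccc3)cc2)c(OC(=O)NC(C)C)c1[Si](C)(C)C | intermediate
12 | 3-(benzyloxy)-2-[4-(benzyloxy)benzyl]-5-methoxy-6-(trimethylsilyl)phenol | COc1cc(OCc2ccccc2)c(Cc2ccc(OCc3ccccc3)cc2)c(O)c1[Si](C)(C)C | intermediate
13 | 3-(benzyloxy)-2-[4-(benzyloxy)benzyl]-5-methoxy-6-(trimethylsilyl)phenyl trifluoromethanesulfonate | COc1cc(OCc2ccccc2)c(Cc2ccc(OCc3ccccc3)cc2)c(OS(=O)(=O)C(F)(F)F)c1[Si](C)(C)C | intermediate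
14 | 4-bromo-2-hydroxybenzaldehyde | O=Cc1ccc(Br)cc1O | starting material
15 | 2-(benzyloxy)-4-bromobenzaldehyde | O=Cc1ccc(Br)cc1OCc1ccccc1 | intermediate
16 | racemic [2-(benzyloxy)-4-bromophenyl][4-(benzyloxy)phenyl]methanol | OC(c1ccc(OCc2ccccc2)cc1)c1ccc(Br)cc1OCc1ccccc1 | intermediate
17 | 2-(benzyloxy)-1-[4-(benzyloxy)benzyl]-4-bromobenzene | Brc1ccc(Cc2ccc(OCc3ccccc3)cc2)c(OCc2ccccc2)c1 | intermediate
18 | ({3-(benzyloxy)-4-[4-(benzyloxy)benzyl]phenyl}ethynyl)trimethylsilane | C[Si](C)(C)C#Cc1ccc(Cc2ccc(OCc3ccccc3)cc2)c(OCc2ccccc2)c1 | intermediate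
19 | 2-(benzyloxy)-1-[4-(benzyloxy)benzyl]-4-ethynylbenzene | C#Cc1ccc(Cc2ccc(OCc3ccccc3)cc2)c(OCc2ccccc2)c1 | intermediate
20 | 4-(benzyloxy)benzyl alcohol | OCc1ccc(OCc2ccccc2)cc1 | starting material
21 | 4-(benzyloxy)benzyl bromide | BrCc1ccc(OCc2ccccc2)cc1 | intermediate
22 | 5-(benzyloxy)-6-[4-(benzyloxy)benzyl]-3-methoxy-1,2-didehydrobenzene (a5-a6 aryne) | COC1=CC(OCc2ccccc2)=C(Cc2ccc(OCc3ccccc3)cc2)C#C1 | intermediate
23 | copper acetylide of alkyne 19 | [Cu]C#Cc1ccc(Cc2ccc(OCc3ccccc3)cc2)c(OCc2ccccc2)c1 | intermediate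
24 | a6-arylcopper bearing the a5 alkynyl group | COc1cc(OCc2ccccc2)c(Cc2ccc(OCc3ccccc3)cc2)c(C#Cc2ccc(Cc3ccc(OCc4ccccc4)cc3)c(OCc3ccccc3)c2)c1[Cu] | intermediate
25 | 1-(benzyloxy)-2,4-bis[4-(benzyloxy)benzyl]-3-({3-(benzyloxy)-4-[4-(benzyloxy)benzyl]phenyl}ethynyl)-5-methoxybenzene | COc1cc(OCc2ccccc2)c(Cc2ccc(OCc3ccccc3)cc2)c(C#Cc2ccc(Cc3ccc(OCc4ccccc4)cc3)c(OCc3ccccc3)c2)c1Cc1ccc(OCc2ccccc2)cc1 | intermediate
26 | 2,4-bis(4-hydroxybenzyl)-3-{2-[3-hydroxy-4-(4-hydroxybenzyl)phenyl]ethyl}-5-methoxyphenol | COc1cc(O)c(Cc2ccc(O)cc2)c(CCc2ccc(Cc3ccc(O)cc3)c(O)c2)c1Cc1ccc(O)cc1 | target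

Total step count: 15. Longest linear sequence: 9 (steps 1 to 7, then 14 and 15).

Steps most likely to fail

Step 14.
- **What may go wrong:** the arylcopper may be protonated by free alkyne before it meets the halide. The acetylide may be benzylated directly. Fluoride or carbonate may consume the labile benzylic bromide. Addition may run in the reverse orientation under the steric pressure of the a4 benzyl group.
- **Fallback:** it uses known chemistry, avoids the aryne, and sets out from phenol 6.
- Magnesium-mediated ortho-formylation (Casnati-Skattebøl type; MgCl2, Et3N, paraformaldehyde, MeCN, reflux) can only strike a6, the single free position ortho to the hydroxyl. It gives 4-(benzyloxy)-3-[4-(benzyloxy)benzyl]-2-hydroxy-6-methoxybenzaldehyde F1.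
- Addition of 4 (2.3 equiv, THF) gives racemic 3-(benzyloxy)-2-[4-(benzyloxy)benzyl]-6-{[4-(benzyloxy)phenyl](hydroxy)methyl}-5-methoxyphenol F2.
- Ionic hydrogenation (Et3SiH, TFA, CH2Cl2) gives 3-(benzyloxy)-2,6-bis[4-(benzyloxy)benzyl]-5-methoxyphenol F3.
- Tf2O and pyridine give 3-(benzyloxy)-2,6-bis[4-(benzyloxy)benzyl]-5-methoxyphenyl trifluoromethanesulfonate F4.
- Copper-free Sonogashira coupling of this hindered triflate with alkyne 19 (Pd(OAc)2, XPhos, Cs2CO3, MeCN, 80 °C) comes back to the route at 25.

Step 6.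
- **What may go wrong:** deprotonation may compete at the doubly benzylic a4 CH2, followed by carbamoyl transfer. A benzyl ether CH2 may be metalated and undergo Wittig rearrangement. An anionic ortho-Fries shift may occur on warming. The electron-rich aryl-silicon bond may be lost by protodesilylation during the acidic quench.
- **Fallback:** it replaces deprotonation by halogen-lithium exchange, sets out from phenol 6 and bypasses steps 5 to 7.
- Amine-catalysed ortho-bromination (NBS, cat. i-Pr2NH, CH2Cl2, -78 °C) gives 3-(benzyloxy)-2-[4-(benzyloxy)benzyl]-6-bromo-5-methoxyphenol F5.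
- HMDS in refluxing THF gives [3-(benzyloxy)-2-[4-(benzyloxy)benzyl]-6-bromo-5-methoxyphenoxy]trimethylsilane F6.
- n-BuLi (THF, -78 °C) exchanges the bromine to give the a6-lithiated aryl silyl ether F7.
- A retro-Brook O-to-C silyl shift then gives lithium 3-(benzyloxy)-2-[4-(benzyloxy)benzyl]-5-methoxy-6-(trimethylsilyl)phenoxide F8.
- Tf2O added to the same flask comes back to the route at 13.

Step 2.
- **What may go wrong:** alkylation may run on past the monoether while starting diol remains, so that the desymmetrisation becomes statistical.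
- **Fallback:** it over-protects and then deprotects selectively, setting out from 2.
- Exhaustive benzylation (BnBr in excess, K2CO3, DMF, 60 °C) gives 2,6-bis(benzyloxy)-4-methoxybenzaldehyde F9.
- Chelation-directed cleavage of one ortho benzyl ether follows with MgBr2·OEt2 (1 equiv, toluene/Et2O, reflux). The magnesium phenoxide chelate formed after the first cleavage ties up the carbonyl oxygen and shuts down the second. This comes back to the route at 3.

Further compounds
F1 | step 14 | 4-(benzyloxy)-3-[4-(benzyloxy)benzyl]-2-hydroxy-6-methoxybenzaldehyde | COc1cc(OCc2ccccc2)c(Cc2ccc(OCc3ccccc3)cc2)c(O)c1C=O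
F2 | step 14 | racemic 3-(benzyloxy)-2-[4-(benzyloxy)benzyl]-6-{[4-(benzyloxy)phenyl](hydroxy)methyl}-5-methoxyphenol | COc1cc(OCc2ccccc2)c(Cc2ccc(OCc3ccccc3)cc2)c(O)c1C(O)c1ccc(OCc2ccccc2)cc1
F3 | step 14 | 3-(benzyloxy)-2,6-bis[4-(benzyloxy)benzyl]-5-methoxyphenol | COc1cc(OCc2ccccc2)c(Cc2ccc(OCc3ccccc3)cc2)c(O)c1Cc1ccc(OCc2ccccc2)cc1
F4 | step 14 | 3-(benzyloxy)-2,6-bis[4-(benzyloxy)benzyl]-5-methoxyphenyl trifluoromethanesulfonate | COc1cc(OCc2ccccc2)c(Cc2ccc(OCc3ccccc3)cc2)c(OS(=O)(=O)C(F)(F)F)c1Cc1ccc(OCc2ccccc2)cc1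
F5 | step 6 | 3-(benzyloxy)-2-[4-(benzyloxy)benzyl]-6-bromo-5-methoxyphenol | COc1cc(OCc2ccccc2)c(Cc2ccc(OCc3ccccc3)cc2)c(O)c1Br
F6 | step 6 | [3-(benzyloxy)-2-[4-(benzyloxy)benzyl]-6-bromo-5-methoxyphenoxy]trimethylsilane | COc1cc(OCc2ccccc2)c(Cc2ccc(OCc3ccccc3)cc2)c(O[Si](C)(C)C)c1Br
F7 | step 6 | a6-lithiated aryl silyl ether | COc1cc(OCc2ccccc2)c(Cc2ccc(OCc3ccccc3)cc2)c(O[Si](C)(C)C)c1[Li]
F8 | step 6 | lithium 3-(benzyloxy)-2-[4-(benzyloxy)benzyl]-5-methoxy-6-(trimethylsilyl)phenoxide | COc1cc(OCc2ccccc2)c(Cc2ccc(OCc3ccccc3)cc2)c([O-])c1[Si](C)(C)C.[Li+]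
F9 | step 2 | 2,6-bis(benzyloxy)-4-methoxybenzaldehyde | COc1cc(OCc2ccccc2)c(C=O)c(OCc2ccccc2)c1
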